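**Plan**

1. Retrosynthesis: both prenyl–C(=O) bonds are cut back to a bis(methyl ester) and the right-ring C1–CH3 bond is cut. Then, in each ring (C1 quaternary, C2 carbinol, C3 alkylidene, C4–C6 methylenes), C1–C6 and C3–C4 are cut. This removes C4–C6 as a propane-1,3-diyl unit and leaves an acyclic bis(β-hydroxy ester) on a chain derived from hexa-1,5-diyne.
2. Forward: hexa-1,5-diyne gives the dialdehyde; an acetate aldol (right) and a propionate aldol (left) follow; syn-hydrostannation and iodination give the bis(iodoalkene). Both rings then arise in one operation (step 8), followed by right-hand methylation and conversion of both esters into the prenyl ketones.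
3. Enabling feature: in each half the carbinol carbon C2 holds, 1,3 to each other, the ester α-carbon C1 (a nucleophile once the C2-alkoxide/ester-enolate chelate forms) and the iodoalkene carbon C3 (an electrophile for palladium). 2-(3-Iodopropyl)pinacolborane, electrophilic at one end and nucleophilic at the other, bridges C1 and C3 in a formal [3+3] annulation.
4. Stereochemistry: both carbinols come from auxiliary-controlled aldols. The left quaternary centre comes from acyclic Fráter–Seebach alkylation (ring carbon introduced last, OH cis to CH3). The right one comes from Fráter–Seebach methylation of the closed ring (CH3 introduced last, trans to OH). Reversing the order from the same carbinol sense gives the opposite quaternary configuration.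
5. Alkene geometry: syn H/Sn addition with tin next to the carbinol, then stereoretentive iodination and coupling.

Key step: step 8

Remark: 1, 3, 5 and 10 are taken as commercial, as is the reagent 1-chloro-3-methylbut-2-ene (prenyl chloride) of step 13. The α-carbon of each hydroxy ester (C2 and C11 of 6–9) becomes an enolate carbon later, so its configuration before step 8 is of no consequence.

**Step 1**
Reactants: 1 hexa-1,5-diyne
Product: 2 octa-2,6-diynedial
Conditions: n-BuLi (2.1 equiv), THF, −78 °C; DMF, −78 to 0 °C; reverse quench into aq. KH2PO4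
Reagents that add atoms: N,N-dimethylformamide CN(C)C=O
Why: Formylation of lithium acetylides with DMF and a buffered reverse quench is the standard route to ynals; no stereocentre is formed.

**Step 2**
Reactants: 2 octa-2,6-diynedial (3 equiv); 3 (S)-2-hydroxy-1,2,2-triphenylethyl acetate ((S)-HYTRA)
Product: 4 (S)-2-hydroxy-1,2,2-triphenylethyl (3S)-3-hydroxy-10-oxodeca-4,8-diynoate
Conditions: 3, LiN(i-Pr)2 (2.1 equiv), THF, −78 to 0 °C; then 2, THF, −100 °C; aq. NH4Cl
Reagents that add atoms: none
Why: Auxiliary-controlled acetate aldol: the dilithiated HYTRA acetate adds to one aldehyde of the excess symmetric dialdehyde (which should secure mono-addition), and its triphenylglycol unit should set the (3S)-carbinol by reagent control.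

**Step 3**
Reactants: 4 HYTRA mono-aldol; 5 (S)-4-benzyl-3-propanoyl-1,3-oxazolidin-2-one
Product: 6 (S)-2-hydroxy-1,2,2-triphenylethyl (3S,10S,11S)-12-[(4S)-4-benzyl-2-oxo-1,3-oxazolidin-3-yl]-3,10-dihydroxy-11-methyl-12-oxododeca-4,8-diynoate
Conditions: 5 (3 equiv), Bu2BOTf, Et3N, CH2Cl2, −78 to 0 °C; 4, −78 to 0 °C; MeOH, pH 7 buffer, H2O2
Reagents that add atoms: none
Why: Evans syn aldol: the Z-boron enolate of 5 adds to the remaining ynal through a Zimmerman–Traxler chair under oxazolidinone control and should give the (10S,11S) adduct, of which only the carbinol configuration is used later.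

**Step 4**
Reactants: 6 bis-aldol carrying both auxiliaries
Product: 7 dimethyl (2S,3S,10S)-3,10-dihydroxy-2-methyldodeca-4,8-diynedioate
Conditions: NaOMe (0.3 equiv), MeOH, 0 °C
Reagents that add atoms: methanol CO
Why: Methoxide transesterification cleaves both the N-acyloxazolidinone and the HYTRA ester to methyl esters; the carbinol centres are not touched.

**Step 5**
Reactants: 7 diynediol diester
Product: 8 dimethyl (2S,3S,4E,8E,10S)-3,10-dihydroxy-2-methyl-4,9-bis(tributylstannyl)dodeca-4,8-dienedioate
Conditions: Bu3SnH (2.5 equiv), Mo(CO)3(CNt-Bu)3 (5 mol %), hydroquinone, THF, 55 °C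
Reagents that add atoms: tributyltin hydride CCCC[SnH](CCCC)CCCC
Why: Molybdenum-isonitrile-catalysed hydrostannation of propargylic alcohols adds H and Sn syn with tin on the alkyne carbon next to the carbinol, which should place each linker CH2 cis to its carbinol carbon as the target requires.

**Step 6**
Reactants: 8 bis(alkenylstannane)
Product: 9 dimethyl (2S,3S,4E,8E,10S)-3,10-dihydroxy-4,9-diiodo-2-methyldodeca-4,8-dienedioate
Conditions: I2 (2.1 equiv), CH2Cl2, 0 °C; aq. Na2S2O3
Reagents that add atoms: iodine I-I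
Why: Iododestannylation of alkenylstannanes proceeds with retention of alkene geometry.

**Step 7**
Reactants: 10 2-(3-bromopropyl)-4,4,5,5-tetramethyl-1,3,2-dioxaborolane
Product: 11 2-(3-iodopropyl)-4,4,5,5-tetramethyl-1,3,2-dioxaborolane
Conditions: NaI (3 equiv), acetone, reflux
Reagents that add atoms: sodium iodide [Na+].[I-]
Why: Finkelstein exchange gives the more reactive primary iodide needed for alkylation at a fully substituted enolate carbon.

**Step 8**
Reactants: 9 bis(iodoalkene) diol diester; 11 2-(3-iodopropyl)pinacolborane (2.4 equiv; one molecule is taken up by each half)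
Product: 13 methyl (1R,2R,3Z)-2-hydroxy-3-{(4Z)-4-[(2S,3R)-2-hydroxy-3-(methoxycarbonyl)cyclohexylidene]butylidene}-1-methylcyclohexane-1-carboxylate, via bis-alkylated diboronate 12 (not isolated)
Conditions: 9, LiN(i-Pr)2 (4.0 equiv), THF, −78 to −20 °C; 11, DMPU, −40 to −10 °C; then PdCl2(dppf) (10 mol %), Cs2CO3, DMF/H2O, 50 °C
Reagents that add atoms: none
Why: LiN(i-Pr)2 converts each half into the lithium alkoxide–ester enolate chelate, whose α-carbon is alkylated by the iodide end of 11 (Fráter–Seebach alkylation); palladium then inserts into each vinyl iodide, the pendant primary boronate transmetalates and C(sp3)–C(sp2) reductive elimination closes the ring (intramolecular B-alkyl Suzuki–Miyaura coupling), so that one propane-1,3-diyl reagent joins C1 and C3 of each half in a formal [3+3] annulation. Each cyclohexane closes from a seven-membered alkyl(alkenyl)palladacycle, the new bond being exo to the alkene, which ends up as the exocyclic alkylidene. The left quaternary centre is controlled by the adjacent (S)-carbinol: in the six-membered lithium chelate the iodoalkenyl group blocks one enolate face and the electrophile enters anti to it, which should give the (2R) configuration of 12 (OH cis to CH3 in the ring); the right α-centre forms in the same sense but is erased in step 9. The alkene geometry is carried over because oxidative addition and reductive elimination retain configuration at the iodoalkene carbon. The step needs C- over O-alkylation and a single alkylation at the right-hand acetate position, which the chelated dianions and exactly four equivalents of base should secure, and it needs intra- over intermolecular coupling, which the six-membered ring size and the modest excess of 11 favour.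

**Step 9**
Reactants: 13 bis-ring diol diester
Product: 14 methyl (1R,2R,3Z)-2-hydroxy-3-{(4Z)-4-[(2R,3S)-2-hydroxy-3-(methoxycarbonyl)-3-methylcyclohexylidene]butylidene}-1-methylcyclohexane-1-carboxylate
Conditions: LiN(i-Pr)2 (3.2 equiv), THF, −78 to −30 °C; MeI, −78 to −20 °C; aq. NH4Cl
Reagents that add atoms: iodomethane CI
Why: Fráter–Seebach alkylation of a cyclic β-hydroxy ester: only the right-hand ester still has an α-hydrogen, and its alkoxide–enolate chelate should take up MeI trans to the alkoxide, so that CO2CH3 ends cis to OH and the quaternary centre is (S), opposite in sense to the left one.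

**Step 10**
Reactants: 14 bis-quaternary diol diester
Product: 15 methyl (1R,2R,3Z)-3-{(4Z)-4-[(2R,3S)-3-(methoxycarbonyl)-3-methyl-2-(triethylsilyloxy)cyclohexylidene]butylidene}-1-methyl-2-(triethylsilyloxy)cyclohexane-1-carboxylate
Conditions: Et3SiOTf (2.5 equiv), 2,6-lutidine, CH2Cl2, 0 °C
Reagents that add atoms: triethylsilyl trifluoromethanesulfonate CC[Si](CC)(CC)OS(=O)(=O)C(F)(F)F
Why: Silyl triflate silylation protects the two hindered allylic alcohols so that only the ester-derived carbons are oxidized later.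

**Step 11**
Reactants: 15 bis(triethylsilyl) ether diester
Product: 16 diol in which both CO2CH3 groups of 15 are reduced to CH2OH (stereocentres and alkenes as in 15)
Conditions: i-Bu2AlH (6 equiv), CH2Cl2, −78 to 0 °C; aq. potassium sodium tartrate
Reagents that add atoms: none
Why: Aluminium hydride reduction of the two neopentyl esters to primary alcohols leaves silyl ethers and alkenes untouched.

**Step 12**
Reactants: 16 bis(neopentyl alcohol)
Product: 17 dialdehyde in which both CH2OH groups of 16 are oxidized to CHO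
Conditions: Dess–Martin periodinane, NaHCO3, CH2Cl2, 0 °C to rt
Reagents that add atoms: none
Why: Dess–Martin oxidation gives the aldehydes; the α-carbons are quaternary, so there is no epimerization, and the silyl ethers block retro-aldol cleavage.

**Step 13**
Reactants: 17 dialdehyde
Product: 18 bis(homoallylic alcohol) in which each CHO of 17 has become CH(OH)CH2CH=C(CH3)2 (both carbinol epimers)
Conditions: BaI2 (3 equiv), lithium biphenylide LiC12H10 (6 equiv), THF, rt (activated Ba); 1-chloro-3-methylbut-2-ene (3 equiv), −78 °C (prenylbarium chloride); 17, THF, −78 °C; aq. NH4Cl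
Reagents that add atoms: 1-chloro-3-methylbut-2-ene CC(C)=CCCl
Why: Allylic barium reagents add to aldehydes through the unsubstituted α-carbon (α-selective allylation), so prenylbarium chloride made in the flask from prenyl chloride should deliver one linear prenyl group to each of the two aldehydes (two molecules of the reagent enter the product); the new carbinol centres are oxidized away in step 14.

**Step 14**
Reactants: 18 bis(homoallylic alcohol)
Product: 19 bis(triethylsilyl) ether of the target
Conditions: Dess–Martin periodinane, NaHCO3, CH2Cl2, 0 °C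
Reagents that add atoms: none
Why: Buffered Dess–Martin oxidation converts homoallylic alcohols to β,γ-unsaturated ketones without moving the alkene into conjugation.

**Step 15**
Reactants: 19 bis(triethylsilyl) ether
Product: 20 1-[(1R,2R,3Z)-2-hydroxy-3-{(4Z)-4-[(2R,3S)-2-hydroxy-3-methyl-3-(4-methylpent-3-enoyl)cyclohexylidene]butylidene}-1-methylcyclohexyl]-4-methylpent-3-en-1-one (target, CNP0297042.3)
Conditions: HF·pyridine, pyridine, THF, 0 °C to rt
Reagents that add atoms: none
Why: Buffered acidic fluoride removes the silyl groups; acidic rather than basic conditions avoid retro-aldol cleavage of the β-hydroxy ketones.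

**Compound list**

1 | hexa-1,5-diyne | C#CCCC#C | starting material
2 | octa-2,6-diynedial | O=CC#CCCC#CC=O | intermediate
3 | (S)-2-hydroxy-1,2,2-triphenylethyl acetate ((S)-HYTRA) | CC(=O)O[C@@H](c1ccccc1)C(O)(c1ccccc1)c1ccccc1 | starting material
4 | (S)-2-hydroxy-1,2,2-triphenylethyl (3S)-3-hydroxy-10-oxodeca-4,8-diynoate | O=CC#CCCC#C[C@@H](O)CC(=O)O[C@@H](c1ccccc1)C(O)(c1ccccc1)c1ccccc1 | intermediate
5 | (S)-4-benzyl-3-propanoyl-1,3-oxazolidin-2-one | CCC(=O)N1[C@@H](Cc2ccccc2)COC1=O | starting material
6 | (S)-2-hydroxy-1,2,2-triphenylethyl (3S,10S,11S)-12-[(4S)-4-benzyl-2-oxo-1,3-oxazolidin-3-yl]-3,10-dihydroxy-11-methyl-12-oxododeca-4,8-diynoate | O=C(N1[C@@H](Cc2ccccc2)COC1=O)[C@@H](C)[C@H](O)C#CCCC#C[C@@H](O)CC(=O)O[C@@H](c1ccccc1)C(O)(c1ccccc1)c1ccccc1 | intermediate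
7 | dimethyl (2S,3S,10S)-3,10-dihydroxy-2-methyldodeca-4,8-diynedioate | COC(=O)[C@@H](C)[C@H](O)C#CCCC#C[C@@H](O)CC(=O)OC | intermediate
8 | dimethyl (2S,3S,4E,8E,10S)-3,10-dihydroxy-2-methyl-4,9-bis(tributylstannyl)dodeca-4,8-dienedioate | COC(=O)[C@@H](C)[C@H](O)/C(=C\CC/C=C(/[Sn](CCCC)(CCCC)CCCC)[C@@H](O)CC(=O)OC)[Sn](CCCC)(CCCC)CCCC | intermediate
9 | dimethyl (2S,3S,4E,8E,10S)-3,10-dihydroxy-4,9-diiodo-2-methyldodeca-4,8-dienedioate | COC(=O)[C@@H](C)[C@H](O)/C(I)=C\CC/C=C(/I)[C@@H](O)CC(=O)OC | intermediate
10 | 2-(3-bromopropyl)-4,4,5,5-tetramethyl-1,3,2-dioxaborolane | BrCCCB1OC(C)(C)C(C)(C)O1 | starting material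
11 | 2-(3-iodopropyl)-4,4,5,5-tetramethyl-1,3,2-dioxaborolane | ICCCB1OC(C)(C)C(C)(C)O1 | intermediate
12 | dimethyl (2R,3S,4E,8E,10S,11R)-3,10-dihydroxy-4,9-diiodo-2-methyl-2,11-bis[3-(4,4,5,5-tetramethyl-1,3,2-dioxaborolan-2-yl)propyl]dodeca-4,8-dienedioate (not isolated) | COC(=O)[C@](C)(CCCB1OC(C)(C)C(C)(C)O1)[C@H](O)/C(I)=C\CC/C=C(/I)[C@@H](O)[C@@H](CCCB1OC(C)(C)C(C)(C)O1)C(=O)OC | intermediate
13 | methyl (1R,2R,3Z)-2-hydroxy-3-{(4Z)-4-[(2S,3R)-2-hydroxy-3-(methoxycarbonyl)cyclohexylidene]butylidene}-1-methylcyclohexane-1-carboxylate | COC(=O)[C@]1(C)CCC/C(=C/CC/C=C2/CCC[C@@H](C(=O)OC)[C@@H]2O)[C@H]1O | intermediate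
14 | methyl (1R,2R,3Z)-2-hydroxy-3-{(4Z)-4-[(2R,3S)-2-hydroxy-3-(methoxycarbonyl)-3-methylcyclohexylidene]butylidene}-1-methylcyclohexane-1-carboxylate | COC(=O)[C@]1(C)CCC/C(=C/CC/C=C2/CCC[C@](C)(C(=O)OC)[C@@H]2O)[C@H]1O | intermediate
15 | bis(triethylsilyl) ether of 14 (both ring hydroxyls silylated) | COC(=O)[C@]1(C)CCC/C(=C/CC/C=C2/CCC[C@](C)(C(=O)OC)[C@@H]2O[Si](CC)(CC)CC)[C@H]1O[Si](CC)(CC)CC | intermediate
16 | diol: both CO2CH3 of 15 reduced to CH2OH, configuration as in 15 | OC[C@]1(C)CCC/C(=C/CC/C=C2/CCC[C@](C)(CO)[C@@H]2O[Si](CC)(CC)CC)[C@H]1O[Si](CC)(CC)CC | intermediate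
17 | dialdehyde: both CH2OH of 16 oxidized to CHO | O=C[C@]1(C)CCC/C(=C/CC/C=C2/CCC[C@](C)(C=O)[C@@H]2O[Si](CC)(CC)CC)[C@H]1O[Si](CC)(CC)CC | intermediate
18 | bis(homoallylic alcohol): each CHO of 17 converted to CH(OH)CH2CH=C(CH3)2, both carbinol epimers | CC(C)=CCC(O)[C@]1(C)CCC/C(=C/CC/C=C2/CCC[C@](C)(C(O)CC=C(C)C)[C@@H]2O[Si](CC)(CC)CC)[C@H]1O[Si](CC)(CC)CC | intermediate
19 | bis(triethylsilyl) ether of the target | CC(C)=CCC(=O)[C@]1(C)CCC/C(=C/CC/C=C2/CCC[C@](C)(C(=O)CC=C(C)C)[C@@H]2O[Si](CC)(CC)CC)[C@H]1O[Si](CC)(CC)CC | intermediate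
20 | 1-[(1R,2R,3Z)-2-hydroxy-3-{(4Z)-4-[(2R,3S)-2-hydroxy-3-methyl-3-(4-methylpent-3-enoyl)cyclohexylidene]butylidene}-1-methylcyclohexyl]-4-methylpent-3-en-1-one | CC(C)=CCC(=O)[C@]1(C)CCC/C(=C/CC/C=C2/CCC[C@](C)(C(=O)CC=C(C)C)[C@@H]2O)[C@H]1O | target

**Totals and risks**

Total: 15 steps. Longest linear sequence: 14 steps (steps 1–6 and 8–15, from hexa-1,5-diyne); step 7 is a one-step side branch.

Steps most likely to fail:

- **Step 8.** The unactivated primary iodide may alkylate the fully substituted left enolate only slowly, the right-hand α-carbon may be alkylated twice, the haloalkylboronate may be lost by γ-elimination at boron, or slow transmetalation of the pinacol boronate may lead to protodeiodination. The fallback sets out from 9 and separates the two bond formations with a more reactive electrophile and a more reactive borane. Fráter–Seebach alkylation of 9 with allyl iodide (LiN(i-Pr)2, THF/DMPU) should give dimethyl (2R,3S,4E,8E,10S,11R)-2,11-diallyl-3,10-dihydroxy-4,9-diiodo-2-methyldodeca-4,8-dienedioate F1. Hydroboration of its two terminal alkenes with 9-BBN should give the bis(B-alkyl-9-BBN) borane F2. Without isolation, F2 undergoes double intramolecular B-alkyl Suzuki–Miyaura coupling (PdCl2(dppf), AsPh3, Cs2CO3, DMF/H2O) and the route is rejoined at 13.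

- **Step 5.** Regiocontrol of tin delivery may be lost at the two hindered internal alkynes (tin on the carbon remote from the carbinol), which would feed the wrong iodoalkene into step 8. The fallback sets out from 2 and moves the hydrometalation to the ynal stage, where conjugation with the aldehyde directs tin to the α-carbon. Bu3SnH with Pd(PPh3)4 (zerovalent palladium) in THF at 0 °C should give (2E,6E)-2,7-bis(tributylstannyl)octa-2,6-dienedial F3. The HYTRA acetate aldol of step 2 then gives the mono-aldol F4, and the Evans propionate aldol of step 3 gives the bis-aldol F5. Methanolysis as in step 4 rejoins the route at 8.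

- **Step 13.** The allylic metal may attack through its γ-carbon (giving the 1,1-dimethylallyl carbinol), or conversion may be incomplete at the neopentyl aldehydes. The fallback sets out from 17 and uses a sulfone-stabilized carbanion that can only bond through its α-carbon. Lithiated (3-methylbut-2-en-1-yl) phenyl sulfone (n-BuLi, THF, −78 °C) should give the bis(β-hydroxy sulfone) F6. Dess–Martin oxidation gives the bis(β-keto sulfone) F7. Reductive desulfonylation with SmI2 (THF/MeOH, −78 °C) proceeds through α-protonation of the dienolate, which keeps the β,γ-alkene, and rejoins the route at 19.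

**Further compounds**

F1 | step 8 | dimethyl (2R,3S,4E,8E,10S,11R)-2,11-diallyl-3,10-dihydroxy-4,9-diiodo-2-methyldodeca-4,8-dienedioate | COC(=O)[C@](C)(CC=C)[C@H](O)/C(I)=C\CC/C=C(/I)[C@@H](O)[C@@H](CC=C)C(=O)OC
F2 | step 8 | dimethyl (2R,3S,4E,8E,10S,11R)-2,11-bis[3-(9-borabicyclo[3.3.1]nonan-9-yl)propyl]-3,10-dihydroxy-4,9-diiodo-2-methyldodeca-4,8-dienedioate | COC(=O)[C@](C)(CCCB1C2CCCC1CCC2)[C@H](O)/C(I)=C\CC/C=C(/I)[C@@H](O)[C@@H](CCCB1C2CCCC1CCC2)C(=O)OC
F3 | step 5 | (2E,6E)-2,7-bis(tributylstannyl)octa-2,6-dienedial | O=C/C(=C\CC/C=C(/[Sn](CCCC)(CCCC)CCCC)C=O)[Sn](CCCC)(CCCC)CCCC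
F4 | step 5 | (S)-2-hydroxy-1,2,2-triphenylethyl (3S,4E,8E)-3-hydroxy-10-oxo-4,9-bis(tributylstannyl)deca-4,8-dienoate | O=C/C(=C\CC/C=C(/[Sn](CCCC)(CCCC)CCCC)[C@@H](O)CC(=O)O[C@@H](c1ccccc1)C(O)(c1ccccc1)c1ccccc1)[Sn](CCCC)(CCCC)CCCC
F5 | step 5 | (S)-2-hydroxy-1,2,2-triphenylethyl (3S,4E,8E,10S,11S)-12-[(4S)-4-benzyl-2-oxo-1,3-oxazolidin-3-yl]-3,10-dihydroxy-11-methyl-12-oxo-4,9-bis(tributylstannyl)dodeca-4,8-dienoate | O=C(N1[C@@H](Cc2ccccc2)COC1=O)[C@@H](C)[C@H](O)/C(=C\CC/C=C(/[Sn](CCCC)(CCCC)CCCC)[C@@H](O)CC(=O)O[C@@H](c1ccccc1)C(O)(c1ccccc1)c1ccccc1)[Sn](CCCC)(CCCC)CCCC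
F6 | step 13 | bis(β-hydroxy sulfone): each CHO of 17 converted to CH(OH)CH(SO2Ph)CH=C(CH3)2, epimer mixture at the new centres | CC(C)=CC(S(=O)(=O)c1ccccc1)C(O)[C@]1(C)CCC/C(=C/CC/C=C2/CCC[C@](C)(C(O)C(C=C(C)C)S(=O)(=O)c3ccccc3)[C@@H]2O[Si](CC)(CC)CC)[C@H]1O[Si](CC)(CC)CC
F7 | step 13 | bis(β-keto sulfone): each CH(OH) of F6 oxidized to C=O | CC(C)=CC(S(=O)(=O)c1ccccc1)C(=O)[C@]1(C)CCC/C(=C/CC/C=C2/CCC[C@](C)(C(=O)C(C=C(C)C)S(=O)(=O)c3ccccc3)[C@@H]2O[Si](CC)(CC)CC)[C@H]1O[Si](CC)(CC)CC
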